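**Retrosynthesis**
- The target is two successive N-acylations of the C2-symmetric all-trans diamine **8** with trichloroacetyl-pyrroles. The second acylation uses the bromopyrrole, which breaks the symmetry at the end.
- **8** comes from the all-trans, head-to-head cyclobutane **7**. **7** is made in one enantio- and diastereodetermining [2+2] homodimerisation of two molecules of the E-alkenyl-2-acetamidoimidazole **6**.
- **6** comes from the α′-bromoenone **4** and N-acetylguanidine. **4** comes from the enone **3**, which is made by cross-metathesis of N-allylphthalimide with methyl vinyl ketone.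
- Rings are formed in this order: the imidazole (step 3), then the cyclobutane (step 4). The two pyrroles are bought in as trichloroacetyl-pyrroles.

Assumptions: imidazole N–H tautomers are interchangeable. The 2-acetamido group serves as the protected 2-aminoimidazole. The catalyst antipode is chosen to give the depicted enantiomer.

**Step 1**
Reactants: **1** N-allylphthalimide; **2** methyl vinyl ketone (MVK)
Product: **3** (E)-2-(4-oxopent-2-en-1-yl)isoindoline-1,3-dione
Conditions: Hoveyda–Grubbs II (5 mol%), MVK (5 equiv), CH2Cl2, 40 °C
Reagents that add atoms: none
Why: Olefin cross-metathesis couples the type-I allyl imide with the type-II enone and releases ethylene. It gives the E-enone selectively and needs no protection of the imide.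

**Step 2**
Reactant: **3**
Product: **4** (E)-2-(5-bromo-4-oxopent-2-en-1-yl)isoindoline-1,3-dione
Conditions: LiHMDS (1.05 equiv), THF, −78 °C; TMSCl; then NBS, −78 °C; use the crude product at once
Reagents that add atoms: NBS, O=C1CCC(=O)N1Br (delivers Br)
Why: Kinetic deprotonation at the methyl (α′) position gives the cross-conjugated 2-silyloxydiene. Electrophilic bromination at its terminal CH2 (Mukaiyama-type α-halogenation) gives the α′-bromoenone and leaves the alkene and the imide untouched.

**Step 3**
Reactants: **4** (bromoenone); **5** N-acetylguanidine
Product: **6** N-[4-((E)-3-phthalimidoprop-1-en-1-yl)-1H-imidazol-2-yl]acetamide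
Conditions: **5** (3 equiv), DMF, 0 °C → 60 °C
Reagents that add atoms: **5** N-acetylguanidine, CC(=O)NC(N)=N (supplies the N–C–N unit and the acetyl group)
Why: N-Alkylation of the acylguanidine at CH2Br, then cyclodehydration onto the ketone (loss of HBr and H2O), is the standard α-haloketone route to 2-acylaminoimidazoles (Hantzsch-type). The E-alkene is retained, giving a vinylimidazole with the acetamide as N-protection.

**Step 4**
Reactants: **6** (molecule 1, the radical-cation partner); **6** (molecule 2, the neutral alkene partner). Two equivalents of **6** are consumed per **7**.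
Product: **7** all-trans-1,2-bis(2-acetamido-1H-imidazol-4-yl)-3,4-bis(phthalimidomethyl)cyclobutane, single enantiomer (= 6 + 6, no by-product)
Conditions: thioxanthylium·chiral imidodiphosphorimidate (IDPi) ion pair (5 mol%), CH2Cl2 (0.1 M in **6**), −40 °C, green LEDs (525 nm), 48 h
Reagents that add atoms: none
Why: Proposed new method: the photoexcited thioxanthylium oxidises the electron-rich vinylimidazole to its radical cation, which is held as a tight ion pair with the chiral IDPi anion. The 2-acylaminoimidazole N–H/N sites hydrogen-bond to the anion. A second, neutral molecule of **6** then adds through its β-carbon (the carbon bearing CH2N) to one enantioface of the radical cation, forming the β–β′ bond. The resulting 1,4-distonic radical cation closes at the two imidazolyl-bearing carbons, and back-electron-transfer regenerates the catalyst. Closure is anti and E-geometry is retained, so all four substituents are mutually trans. The closest known reactions are the radical-cation [2+2] dimerisation of E-anethole (head-to-head, all-trans) and asymmetric counteranion-directed photoredox catalysis. The new feature is a heteroaryl-vinyl substrate with enantiocontrol from a chiral anion. The allylic nitrogen is an imide, so it is not oxidised and cannot trap the radical cation. All four cyclobutane stereocentres are set here and nothing later touches them.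

**Step 5**
Reactant: **7**
Product: **8** 1,2-bis(2-amino-1H-imidazol-4-yl)-3,4-bis(aminomethyl)cyclobutane, all-trans, isolated as the tetrahydrochloride
Conditions: (a) N2H4·H2O (20 equiv), EtOH, 80 °C, 16 h; filter off phthalhydrazide, concentrate; (b) 3 M HCl, MeOH, 60 °C, 6 h; concentrate, C18 desalting
Reagents that add atoms: none
Why: Ing–Manske hydrazinolysis removes both phthalimides. Acid hydrolysis then removes the labile acylguanidine-type acetyl groups and gives the amine hydrochlorides. The cyclobutane C–H bonds are not acidic enough to epimerise under these conditions.

**Step 6**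
Reactants: **8** (as 8·4HCl); **9** 2-(trichloroacetyl)pyrrole
Product: **10** mono-pyrrole-2-carboxamide (one CH2NH2 left free)
Conditions: 8·4HCl (1.3 equiv), **9** (1.0 equiv), Et3N (6 equiv), DMF, 0 °C → rt, 12 h; C18 chromatography, recycle **8**
Reagents that add atoms: **9** 2-(trichloroacetyl)pyrrole, O=C(C(Cl)(Cl)Cl)c1ccc[nH]1 (delivers the pyrrole-2-carbonyl group)
Why: Trichloroacetyl-pyrroles acylate aliphatic primary amines by haloform-type acyl transfer (CHCl3 is lost) and leave the weakly nucleophilic 2-aminoimidazoles alone. Because **8** is C2-symmetric, the two amines are equivalent and the mono-acylated product is a single compound, which is separated from the statistical mixture.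

**Step 7**
Reactants: **10**; **11** 4-bromo-2-(trichloroacetyl)pyrrole
Product: **12** desbromosceptrine
Conditions: **11** (1.3 equiv), Et3N, DMF, rt, 12 h; reverse-phase HPLC
Reagents that add atoms: **11** 4-bromo-2-(trichloroacetyl)pyrrole, O=C(C(Cl)(Cl)Cl)c1cc(Br)c[nH]1 (delivers the 4-bromopyrrole-2-carbonyl group)
Why: The same chemoselective trichloroacetyl acylation puts the bromopyrrole on the remaining amine, giving the target with a single bromine.

**Compound list**
1 | N-allylphthalimide | C=CCN1C(=O)c2ccccc2C1=O | starting material
2 | methyl vinyl ketone | C=CC(C)=O | starting material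
3 | (E)-2-(4-oxopent-2-en-1-yl)isoindoline-1,3-dione | CC(=O)/C=C/CN1C(=O)c2ccccc2C1=O | intermediate
4 | (E)-2-(5-bromo-4-oxopent-2-en-1-yl)isoindoline-1,3-dione | O=C(CBr)/C=C/CN1C(=O)c2ccccc2C1=O | intermediate
5 | N-acetylguanidine | CC(=O)NC(N)=N | starting material
6 | N-[4-((E)-3-phthalimidoprop-1-en-1-yl)-1H-imidazol-2-yl]acetamide | CC(=O)Nc1ncc(/C=C/CN2C(=O)c3ccccc3C2=O)[nH]1 | intermediate
7 | all-trans bis(acetamidoimidazolyl)bis(phthalimidomethyl)cyclobutane | CC(=O)Nc1ncc([C@H]2[C@H](CN3C(=O)c4ccccc4C3=O)[C@@H](CN3C(=O)c4ccccc4C3=O)[C@@H]2c2cnc(NC(C)=O)[nH]2)[nH]1 | intermediate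
8 | all-trans bis(aminoimidazolyl)bis(aminomethyl)cyclobutane (free base drawn) | Nc1ncc([C@H]2[C@H](CN)[C@@H](CN)[C@@H]2c2cnc(N)[nH]2)[nH]1 | intermediate
9 | 2-(trichloroacetyl)pyrrole | O=C(C(Cl)(Cl)Cl)c1ccc[nH]1 | starting material
10 | mono-pyrrole-2-carboxamide of 8 | Nc1ncc([C@H]2[C@H](CNC(=O)c3ccc[nH]3)[C@@H](CN)[C@@H]2c2cnc(N)[nH]2)[nH]1 | intermediate
11 | 4-bromo-2-(trichloroacetyl)pyrrole | O=C(C(Cl)(Cl)Cl)c1cc(Br)c[nH]1 | starting material
12 | desbromosceptrine | Nc1ncc([C@H]2[C@H](CNC(=O)c3ccc[nH]3)[C@@H](CNC(=O)c3cc(Br)c[nH]3)[C@@H]2c2cnc(N)[nH]2)[nH]1 | target

**Totals:** 7 steps in total; the longest linear sequence is 7 steps.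

**Three steps most likely to fail**
1. **Step 4, the proposed new step (enantioselective radical-cation [2+2] homodimerisation).** Enantiocontrol may be low, all-trans selectivity may be only moderate, or the N–H azole radical cation may decompose.
   - Fallback: run the dimerisation with an achiral photooxidant (Ru(bpz)3 or an acridinium, as in known radical-cation [2+2] cycloadditions) to give racemic all-trans **7**. Resolve **7** by preparative chiral SFC/HPLC, then continue with steps 5–7.
2. **Step 2 (regioselective α′-bromination of the γ-amido enone).** Deprotonation at the γ-CH2 or bromination of the diene at the wrong terminus would give the wrong bromoketone.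
   - Fallback: make the bromomethyl ketone by homologation instead. Convert (E)-4-phthalimidobut-2-enoic acid to the acid chloride, treat with TMSCHN2, then HBr, to give **4** without enolate chemistry.
3. **Step 3 (acetylguanidine with the bromoenone).** Aza-Michael addition to the enone or polymerisation of **4** could outcompete cyclisation.
   - Fallback: build the azole from an α-aminoketone. Convert **4** to the α-azidoketone (NaN3) and reduce it under Staudinger conditions (PPh3, H2O, then HCl to trap the amine salt). Condense the aminoketone with cyanamide (aqueous, pH 4.5, 95 °C) to give the 2-aminoimidazole, then re-acetylate (Ac2O, pyridine) to give **6**.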